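The route makes the bond between the quaternary, methyl-bearing cyclobutane carbon (C-4) and the allylic bridgehead CH (C-9) last. In the target the C-3 oxygen lies anti to this bond and 1,4 to C-8, the enone carbon that bears the vinylic methyl; with C-8 as a ketone this is the retron of an enolate–epoxide opening. The kinetic C-9 enolate of a cis-fused cyclohexenone–cycloheptene oxide attacks the tertiary epoxide carbon: one operation closes the cyclobutane and the bicyclo[3.1.1]heptenone ring (C-4 to C-9), sets the quaternary centre by inversion and frees the C-3 hydroxyl in the tiglate configuration. The precursor is a himachalane-type bicycle whose stereocentres are all relayed from C-1.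

Key step: step 11

Remark: ring carbons are called C-1 to C-11 in the order of the target SMILES: C-1 (angelate carbinol), C-2 (CH2), C-3 (tiglate carbinol), C-4 (quaternary C–CH3), C-5 (CH next to the ketone), C-6 (C=O), C-7 (=CH), C-8 (=C–CH3), C-9 (allylic CH), C-10 (CH), C-11 (CMe2).

Assumption: compounds 1, 2, 6, 9, 20 and 24 are bought; if 1 is not on offer it is one oxidation away from methyl hydroxypivalate.

Step 1
Reactants: 1 methyl 2,2-dimethyl-3-oxopropanoate; 2 allyltributylstannane
Product: 3 methyl (3R)-3-hydroxy-2,2-dimethylhex-5-enoate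
Conditions: (R)-BINOL (20 mol %), Ti(OiPr)4 (10 mol %), 4 Å MS, CH2Cl2, −20 °C; then H2O
Reagents that add atoms: allyltributylstannane 2, C=CC[Sn](CCCC)(CCCC)CCCC
Why: Keck asymmetric allylation: the (R)-BINOL titanium complex should deliver the allyl group to the Re face of the non-enolisable aldehyde and so set C-1 as R, the only stereocentre made by catalysis.

Step 2
Reactants: 3 methyl (3R)-3-hydroxy-2,2-dimethylhex-5-enoate
Product: 4 (3R)-2,2-dimethylhex-5-ene-1,3-diol
Conditions: LiAlH4, THF, 0 °C; then H2O
Reagents that add atoms: none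
Why: Hydride reduction of the ester to the primary alcohol, which leaves the carbinol centre and the alkene untouched.

Step 3
Reactants: 4 (3R)-2,2-dimethylhex-5-ene-1,3-diol
Product: 5 (3R)-3-hydroxy-2,2-dimethylhex-5-enal
Conditions: TEMPO (10 mol %), PhI(OAc)2, CH2Cl2, 25 °C
Reagents that add atoms: none
Why: TEMPO-catalysed oxoammonium oxidation is selective for the primary over the secondary alcohol, and the quaternary α-carbon rules out epimerisation or elimination of the β-hydroxy aldehyde.

Step 4
Reactants: 5 (3R)-3-hydroxy-2,2-dimethylhex-5-enal; 6 (triphenylphosphoranylidene)ketene (Bestmann ylide)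
Product: 8 (6R)-6-allyl-5,5-dimethyl-5,6-dihydro-2H-pyran-2-one, via ester ylide 7 (not isolated)
Conditions: toluene, 110 °C
Reagents that add atoms: (triphenylphosphoranylidene)ketene 6, O=C=C=P(c1ccccc1)(c1ccccc1)c1ccccc1
Why: Bestmann cascade: the alcohol adds to the ketene ylide to give the ester-stabilised ylide, and an intramolecular Wittig olefination of the aldehyde closes the unsaturated six-membered lactone, whose ring fixes the alkene as Z.

Step 5
Reactants: 8 (6R)-6-allyl-5,5-dimethyl-5,6-dihydro-2H-pyran-2-one; 9 (E)-1-(dimethylamino)-3-(tert-butyldimethylsilyloxy)buta-1,3-diene (Rawal's diene)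
Product: 10 cis-fused lactone cycloadduct (C-4 lactone carbonyl; C-6 NMe2; C-8 silyl enol ether; ring-fusion hydrogens at C-5 and C-10 cis and on the face of the allyl group)
Conditions: toluene, 130 °C, sealed tube
Reagents that add atoms: Rawal's diene 9, CN(C)/C=C/C(=C)O[Si](C)(C)C(C)(C)C
Why: Diels–Alder reaction: the CH2 terminus of the aminosiloxy diene bonds to the β-carbon C-10 and the amino terminus to C-5, suprafacial addition to the ring alkene makes the C-5/C-10 fusion cis, and approach anti to the C-1 allyl group and the axial C-11 methyl should relay C-1 to C-5 and C-10.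

Step 6
Reactants: 10 cis-fused lactone cycloadduct
Product: 11 hydroxy methyl ketone (C-4 acetyl on C-5; free C-1 hydroxyl; in equilibrium with its six-membered hemiketal)
Conditions: CH3Li (1.1 equiv), THF, −78 °C; then H2O
Reagents that add atoms: methyllithium, [Li]C
Why: Single addition of CH3Li to the lactone carbonyl gives a tetrahedral alkoxide that is stable at −78 °C and collapses on work-up to the methyl ketone, which brings in the C-4 methyl group while the silyl enol ether masks the C-8 ketone.

Step 7
Reactants: 11 hydroxy methyl ketone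
Product: 12 isopropenyl carbinol (C-4(CH3)=CH2 on C-5; C-6 NMe2 and C-8 silyl enol ether intact)
Conditions: Ph3PCH3Br, KOtBu, THF, 0 to 25 °C
Reagents that add atoms: methylenetriphenylphosphorane, C=P(c1ccccc1)(c1ccccc1)c1ccccc1
Why: Wittig methylenation of the open keto form turns the acetyl group into the isopropenyl group needed for ring closure; the β-amino group is a poor leaving group under base and the hemiketal keeps the ketone concentration low, which should protect C-5.

Step 8
Reactants: 12 isopropenyl carbinol
Product: 14 cis-5-[(3R)-3-(tert-butyldimethylsilyloxy)-2-methylhex-5-en-2-yl]-4-(prop-1-en-2-yl)cyclohex-2-en-1-one, via bis-silyl intermediate 13 (not isolated)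
Conditions: TBSOTf, 2,6-lutidine, CH2Cl2, −78 to 0 °C; then 1 M HCl, THF, 0 °C
Reagents that add atoms: tert-butyldimethylsilyl triflate, CC(C)(C)[Si](C)(C)OS(=O)(=O)C(F)(F)F
Why: Silylation of the C-1 alcohol before dilute acid hydrolyses the silyl enol ether and eliminates dimethylamine (E1cB) means that the cyclohex-2-enone never meets a free hydroxyl that could add to it in an oxa-Michael reaction; the C-6 stereocentre is lost on purpose.

Step 9
Reactants: 14 silyl ether dienone
Product: 15 cis-fused bicyclic dienone (cyclohex-2-enone C-5 to C-10 with C-8 ketone, fused at C-5/C-10 to the cycloheptene with C-3=C-4; C-1 OTBS on the face of the six-membered ring)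
Conditions: second-generation Grubbs catalyst, (H2IMes)(PCy3)Cl2Ru=CHPh (5 mol %), CH2Cl2, 40 °C
Reagents that add atoms: none
Why: Ring-closing metathesis of the allyl terminus with the isopropenyl group forms the seven-membered ring and its trisubstituted C-3=C-4 alkene, while the electron-poor enone alkene stays out.

Step 10
Reactants: 15 cis-fused bicyclic dienone
Product: 16 C-3/C-4 epoxide (oxygen on the face of H-5 and H-10, anti to the C-1 silyloxy group)
Conditions: mCPBA, NaHCO3, CH2Cl2, 0 °C
Reagents that add atoms: 3-chloroperbenzoic acid, OOC(=O)c1cccc(Cl)c1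
Why: Prilezhaev epoxidation of the electron-rich trisubstituted alkene in preference to the enone; attack on the convex face, anti to the six-membered ring at C-5 and to the C-1 silyloxy group, should set C-3 and the C-4 configuration that the next step inverts.

Step 11
Reactants: 16 C-3/C-4 epoxide
Product: 18 tricyclic hydroxy enone (C-1 OTBS; C-3 OH; C-8 ketone; C-6=C-7 alkene), via potassium enolate 17 (not isolated)
Conditions: KN(SiMe3)2 (1.1 equiv), THF, −78 to 25 °C; then H2O
Reagents that add atoms: none
Why: KN(SiMe3)2 removes a kinetic α′ proton at C-9 to give the cross-conjugated enolate, whose C-9 attacks the tertiary epoxide carbon C-4 from the face opposite to the C-4–O bond and frees the C-3 alkoxide. The closest known reaction types are the Stork epoxynitrile cyclisation, which gives cyclobutanes by exo opening of an epoxide, and the keto tosylate alkylations that close the bicyclo[3.1.1]heptanone core of nopinone-type ketones. The C-4–C-9 bond closes the cyclobutane in the 4-exo-tet mode and, with it, the bicyclo[3.1.1]heptenone ring C-4 to C-9, the last ring of the skeleton. C-4 is set by inversion at the epoxide carbon, C-3 keeps the epoxide configuration so that its oxygen ends anti to the new bond as in the target, and C-9 can only be bridged on the face fixed by the cis fusion at C-5 and C-10. The step needs deprotonation at C-9 and not at the vinylogous, tertiary C-5–H, which kinetic conditions should secure, and exo attack at C-4 instead of endo attack at C-3, which the collinear approach requires; C-7 has no nucleophilic character in this enolate, so the isomeric cyclobutanone cannot form.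

Step 12
Reactants: 18 tricyclic hydroxy enone
Product: 19 C-8 methyl carbinol (tertiary allylic alcohol at C-8; C-3 OH; C-1 OTBS)
Conditions: CH3Li (3 equiv), THF, −78 °C; then H2O
Reagents that add atoms: methyllithium, [Li]C
Why: 1,2-Addition of CH3Li to the non-enolisable bicyclic enone (C-9 is a bridgehead) brings in the C-8 methyl group, most likely from the face of the C-10 bridge; the new C-8 carbinol centre is lost two steps later.

Step 13
Reactants: 19 C-8 methyl carbinol; 20 tigloyl chloride
Product: 21 C-3 tiglate of 19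
Conditions: DMAP, Et3N, CH2Cl2, 0 to 25 °C
Reagents that add atoms: tigloyl chloride 20, C/C=C(\C)C(=O)Cl
Why: DMAP-catalysed acylation of the secondary C-3 alcohol; the tertiary allylic alcohol at C-8 is too hindered to react and the E acyl group has no tendency to isomerise.

Step 14
Reactants: 21 C-3 tiglate of 19
Product: 22 C-1 silyl ether of the C-3 tiglate enone (C-6 ketone; C-7=C-8 with the C-8 methyl)
Conditions: pyridinium chlorochromate, C5H5NH[CrO3Cl], 4 Å MS, CH2Cl2, 25 °C
Reagents that add atoms: pyridinium chlorochromate, [O-][Cr](=O)(=O)Cl.c1cc[nH+]cc1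
Why: Dauben–Babler oxidative transposition: the chromate ester of the tertiary allylic alcohol shifts suprafacially from C-8 to C-6 in a [3,3] rearrangement and is oxidised there, which gives the verbenone-type enone without a free cation next to the cyclobutane.

Step 15
Reactants: 22 C-1 silyl ether
Product: 23 C-1 alcohol (C-3 tiglate; enone as in the target)
Conditions: HF·pyridine, THF, 0 to 25 °C
Reagents that add atoms: none
Why: Fluoride cleavage of the silyl ether under mildly acidic conditions, which avoid migration of the tiglate from C-3 to C-1 and leave the enone untouched.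

Step 16
Reactants: 23 C-1 alcohol; 24 angelic acid
Product: 25 target, 7-angeloyloxy-9-tigloyloxylongipin-2-en-1-one (CNP0236543.4)
Conditions: 24, 2,4,6-trichlorobenzoyl chloride, Et3N, toluene, 25 °C; then 23, 80 °C
Reagents that add atoms: angelic acid 24, C/C=C(/C)C(=O)O
Why: Yamaguchi-type esterification through the mixed 2,4,6-trichlorobenzoic anhydride without DMAP, conditions under which the Z acyl group should be transferred to the hindered C-1 alcohol without isomerisation to the tiglate.

Compound list
1 | methyl 2,2-dimethyl-3-oxopropanoate | O=CC(C)(C)C(=O)OC | starting material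
2 | allyltributylstannane | C=CC[Sn](CCCC)(CCCC)CCCC | starting material
3 | methyl (3R)-3-hydroxy-2,2-dimethylhex-5-enoate | C=CC[C@@H](O)C(C)(C)C(=O)OC | intermediate
4 | (3R)-2,2-dimethylhex-5-ene-1,3-diol | C=CC[C@@H](O)C(C)(C)CO | intermediate
5 | (3R)-3-hydroxy-2,2-dimethylhex-5-enal | C=CC[C@@H](O)C(C)(C)C=O | intermediate
6 | (triphenylphosphoranylidene)ketene (Bestmann ylide) | O=C=C=P(c1ccccc1)(c1ccccc1)c1ccccc1 | starting material
7 | (3R)-2,2-dimethyl-1-oxohex-5-en-3-yl (triphenylphosphoranylidene)acetate (ester ylide) | C=CC[C@@H](OC(=O)C=P(c1ccccc1)(c1ccccc1)c1ccccc1)C(C)(C)C=O | intermediate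
8 | (6R)-6-allyl-5,5-dimethyl-5,6-dihydro-2H-pyran-2-one | C=CC[C@H]1OC(=O)C=CC1(C)C | intermediate
9 | (E)-1-(dimethylamino)-3-(tert-butyldimethylsilyloxy)buta-1,3-diene (Rawal's diene) | CN(C)/C=C/C(=C)O[Si](C)(C)C(C)(C)C | starting material
10 | cis-fused cycloadduct: 3-allyl-8-(dimethylamino)-4,4-dimethyl-6-(tert-butyldimethylsilyloxy)-3,4,4a,5,8,8a-hexahydro-1H-isochromen-1-one; ring-fusion H cis and on the face of the allyl group, NMe2 cis to the lactone carbonyl | C=CC[C@H]1OC(=O)[C@@H]2[C@H](N(C)C)C=C(O[Si](C)(C)C(C)(C)C)C[C@@H]2C1(C)C | intermediate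
11 | hydroxy methyl ketone (open form of the methyl hemiketal): cyclohexene with C-5 acetyl, C-6 NMe2, C-8 silyl enol ether, C-10 bearing CMe2–CH(OH)–allyl | C=CC[C@@H](O)C(C)(C)[C@H]1CC(O[Si](C)(C)C(C)(C)C)=C[C@@H](N(C)C)[C@H]1C(C)=O | intermediate
12 | isopropenyl carbinol: as 11 with C-4(CH3)=CH2 in place of the acetyl group | C=CC[C@@H](O)C(C)(C)[C@H]1CC(O[Si](C)(C)C(C)(C)C)=C[C@@H](N(C)C)[C@H]1C(C)=C | intermediate
13 | bis-silyl intermediate: C-1 silyl ether of 12 | C=CC[C@@H](O[Si](C)(C)C(C)(C)C)C(C)(C)[C@H]1CC(O[Si](C)(C)C(C)(C)C)=C[C@@H](N(C)C)[C@H]1C(C)=C | intermediate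
14 | cis-5-[(3R)-3-(tert-butyldimethylsilyloxy)-2-methylhex-5-en-2-yl]-4-(prop-1-en-2-yl)cyclohex-2-en-1-one | C=CC[C@@H](O[Si](C)(C)C(C)(C)C)C(C)(C)[C@H]1CC(=O)C=C[C@H]1C(C)=C | intermediate
15 | cis-fused bicyclo[5.4.0]undecadienone: C-8 ketone, C-6=C-7 and C-3=C-4 alkenes, C-4 methyl, C-11 gem-dimethyl, C-1 OTBS cis to C-6 and C-9 | CC(C)(C)[Si](C)(C)O[C@@H]1CC=C(C)[C@@H]2C=CC(=O)C[C@@H]2C1(C)C | intermediate
16 | C-3/C-4 epoxide of 15, oxygen syn to H-5 and H-10 and anti to the C-1 silyloxy group | CC(C)(C)[Si](C)(C)O[C@@H]1C[C@H]3O[C@@]3(C)[C@@H]2C=CC(=O)C[C@@H]2C1(C)C | intermediate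
17 | potassium C-8/C-9 enolate of 16 | CC(C)(C)[Si](C)(C)O[C@@H]1C[C@H]3O[C@@]3(C)[C@@H]2C=CC([O-])=C[C@@H]2C1(C)C.[K+] | intermediate
18 | tricyclic hydroxy enone: longipinane skeleton with C-1 OTBS, C-3 OH, C-8 ketone, C-6=C-7 alkene | CC(C)(C)[Si](C)(C)O[C@@H]1C[C@@H](O)[C@@]2(C)[C@@H]3C=CC(=O)[C@H]2[C@@H]3C1(C)C | intermediate
19 | C-8 methyl carbinol: tertiary allylic alcohol at C-8 (hydroxyl on the side of the C-4 bridge), C-3 OH, C-1 OTBS | CC(C)(C)[Si](C)(C)O[C@@H]1C[C@@H](O)[C@@]2(C)[C@@H]3C=C[C@](C)(O)[C@H]2[C@@H]3C1(C)C | intermediate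
20 | tigloyl chloride, (E)-2-methylbut-2-enoyl chloride | C/C=C(\C)C(=O)Cl | starting material
21 | C-3 tiglate of 19 | CC(C)(C)[Si](C)(C)O[C@@H]1C[C@@H](OC(=O)/C(C)=C/C)[C@@]2(C)[C@@H]3C=C[C@](C)(O)[C@H]2[C@@H]3C1(C)C | intermediate
22 | C-1 tert-butyldimethylsilyl ether of the C-3 tiglate enone (C-6 ketone, C-7=C-8 with C-8 methyl) | CC(C)(C)[Si](C)(C)O[C@@H]1C[C@@H](OC(=O)/C(C)=C/C)[C@@]2(C)[C@@H]3C(=O)C=C(C)[C@H]2[C@@H]3C1(C)C | intermediate
23 | C-1 alcohol with C-3 tiglate (target without the angelate) | O[C@@H]1C[C@@H](OC(=O)/C(C)=C/C)[C@@]2(C)[C@@H]3C(=O)C=C(C)[C@H]2[C@@H]3C1(C)C | intermediate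
24 | angelic acid, (Z)-2-methylbut-2-enoic acid | C/C=C(/C)C(=O)O | starting material
25 | target CNP0236543.4: C-1 (R) angelate, C-3 (R) tiglate, C-4 (R), C-5 (R), C-9 (R), C-10 (S) | C/C=C(/C)C(=O)O[C@@H]1C[C@@H](OC(=O)/C(C)=C/C)[C@@]2(C)[C@@H]3C(=O)C=C(C)[C@H]2[C@@H]3C1(C)C | target

Total step count: 16. Longest linear sequence: 16 steps (1 to 25).

Steps most likely to fail

Step 11: the enolate may not attack the fully substituted epoxide carbon, or proton transfer to the C-5 dienolate may open the epoxide by elimination. Fallback: from 16, LiN(iPr)2 and Me3SiCl at −78 °C would give the cross-conjugated trimethylsilyl enol ether F1; TiCl4 in CH2Cl2 at −78 °C would then open the epoxide at its tertiary carbon in a Mukaiyama-type closure with cation-like character, which comes back to 18 after aqueous work-up.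

Step 5: cycloaddition at the β-carbon next to the quaternary C-11 may be too slow, so that the diene decomposes first. Fallback: from 5, esterification with (phenylsulfonyl)acetic acid (DCC, DMAP) would give the sulfonylacetate F2, and an intramolecular Knoevenagel condensation (piperidine, AcOH) the 3-(phenylsulfonyl) lactone F3, a much stronger dienophile. Cycloaddition with 9 would give the sulfonyl cycloadduct F4, and reductive desulfonylation with SmI2 in THF–MeOH, with protonation of the lactone enolate on the convex face, comes back to 10.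

Step 7: the open ketone may epimerise at C-5 (loss of the cis fusion) or lose the amine by retro-Michael reaction under the basic ylide. Fallback: from 10, excess CH3Li would give the tertiary carbinol diol F5, and TBSOTf with 2,6-lutidine the secondary silyl ether F6. Dehydration of the tertiary alcohol with the Burgess reagent comes back to 13 without a ketone at C-4 ever being formed.

Further compounds
F1 | step 11 | trimethylsilyl enol ether of 16 (C-8 OSiMe3, C-8=C-9) | CC(C)(C)[Si](C)(C)O[C@@H]1C[C@H]3O[C@@]3(C)[C@@H]2C=CC(O[Si](C)(C)C)=C[C@@H]2C1(C)C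
F2 | step 5 | (3R)-2,2-dimethyl-1-oxohex-5-en-3-yl (phenylsulfonyl)acetate | C=CC[C@@H](OC(=O)CS(=O)(=O)c1ccccc1)C(C)(C)C=O
F3 | step 5 | (6R)-6-allyl-5,5-dimethyl-3-(phenylsulfonyl)-5,6-dihydro-2H-pyran-2-one | C=CC[C@H]1OC(=O)C(S(=O)(=O)c2ccccc2)=CC1(C)C
F4 | step 5 | sulfonyl cycloadduct: 10 with phenylsulfonyl in place of H-5 | C=CC[C@H]1OC(=O)[C@]2(S(=O)(=O)c3ccccc3)[C@H](N(C)C)C=C(O[Si](C)(C)C(C)(C)C)C[C@@H]2C1(C)C
F5 | step 7 | tertiary carbinol diol: 11 with C-4(CH3)2OH in place of the acetyl group | C=CC[C@@H](O)C(C)(C)[C@H]1CC(O[Si](C)(C)C(C)(C)C)=C[C@@H](N(C)C)[C@H]1C(C)(C)O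
F6 | step 7 | secondary silyl ether of F5 (C-1 OTBS, tertiary C-4 OH free) | C=CC[C@@H](O[Si](C)(C)C(C)(C)C)C(C)(C)[C@H]1CC(O[Si](C)(C)C(C)(C)C)=C[C@@H](N(C)C)[C@H]1C(C)(C)O
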